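The strategy reads butyrolactone C4, with its three carbon arms (C3H2–C2 carboxyl, C5H2–O, pyranone C6), as C4 of a 2-furoate. A single copper-carbene (2+1) cycloaddition of ethyl diazoacetate to the ester-free C4=C5 bond of methyl furan-2-carboxylate breaks the aromaticity. It makes the lasting C4–C3 bond and a sacrificial C5–C3 bond, and it fixes C4 absolutely. The precursor is just this pair of commercial reagents. Ozonolysis, allylation (sets pyranone C6), retro-aldol unzipping and lactonisation give a trans lactone. Formyl reduction, allyl cleavage, Z-olefination with a dihydro-β-ionone-derived phosphonate and an acid-driven acyl transfer from O–C6 to O–C5 then close both lactone rings.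

Key step: step 1

Assumption: the (R,R)-antipode of the isopropyl bis(oxazoline) is taken to give the (1R,5R,6R) series; both antipodes are commercial, so the ligand is exchanged if the sense of induction proves opposite.
Stereochemical check: CIP analysis of the target gives 6R (pyranone) and 4R (butyrolactone), which corresponds to trans-(4R,5R)-11 and to exo-(1R,5R,6R)-3, so no structure needs correction.

Step 1
Reactants: 1 methyl furan-2-carboxylate; 2 ethyl diazoacetate
Product: 3 6-ethyl 3-methyl (1R,5R,6R)-2-oxabicyclo[3.1.0]hex-3-ene-3,6-dicarboxylate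
Conditions: Cu(OTf)2 (1 mol %), (R,R)-iPr-box (1.2 mol %), PhNHNH2 (cat.), CH2Cl2, 0 °C, slow addition of 2 to excess 1; recrystallisation (pentane/CH2Cl2)
Reagents that add atoms: none
Why: Cu(I), formed in situ by phenylhydrazine reduction, expels N2 from 2 to give an electrophilic bis(oxazoline) copper carbene, which adds to furan C4=C5 in a concerted but asynchronous (2+1) cycloaddition that starts at the nucleophilic C4. The closest known reaction type is the copper bis(oxazoline)-catalysed asymmetric cyclopropanation of enol ethers and furan-2-carboxylates with diazoacetates. The three-membered ring closes by suprafacial addition of the single carbene carbon to both alkene termini, so the cis ring fusion is obligatory. C1 and C5 (the furan face, hence the future butyrolactone C4) are controlled by the C2-symmetric ligand, whose isopropyl groups leave one trajectory to the carbene open, while C6 is controlled by the substrate, the ester turning away from the heterocycle (exo, convex face). Site selectivity is needed and is secured by the C2 ester, which depletes C2=C3 and also leaves the push–pull enol ether of 3 too electron-poor for a second addition, while excess 1 and slow addition of 2 hold back carbene dimerisation. Recrystallisation of 3 should raise the enantiomeric purity before the material is carried on.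

Step 2
Reactants: 3 6-ethyl 3-methyl (1R,5R,6R)-2-oxabicyclo[3.1.0]hex-3-ene-3,6-dicarboxylate
Product: 5 ethyl (1R,2R,3R)-2-formyl-3-[(2-methoxy-2-oxoacetyl)oxy]cyclopropane-1-carboxylate, via secondary ozonide 4 (not isolated)
Conditions: O3, CH2Cl2, −78 °C; then Me2S, −78 °C → rt
Reagents that add atoms: ozone [O-][O+]=O
Why: Criegee ozonolysis with reductive work-up attacks the only C=C bond (an enol ether), so furan C3 becomes the formyl carbon and furan C2 ends as a methyl oxalyl ester on the cyclopropanol oxygen, leaving the three ring stereocentres untouched.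

Step 3
Reactants: 5 ethyl (1R,2R,3R)-2-formyl-3-[(2-methoxy-2-oxoacetyl)oxy]cyclopropane-1-carboxylate; 6 allyltrimethylsilane
Product: 7 ethyl (1R,2S,3R)-2-[(1R)-1-hydroxybut-3-en-1-yl]-3-[(2-methoxy-2-oxoacetyl)oxy]cyclopropane-1-carboxylate
Conditions: BF3·OEt2 (1.1 equiv), CH2Cl2, −78 °C; aq. NaHCO3; crude product used directly
Reagents that add atoms: none
Why: Hosomi–Sakurai allylation through an open transition state, in which the BF3-bound cyclopropanecarbaldehyde reacts in its bisected conformer under Felkin–Anh control by the adjacent ring stereocentre (future C4), which should set the carbinol carbon, the future pyranone C6, as R.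

Step 4
Reactants: 7 ethyl (1R,2S,3R)-2-[(1R)-1-hydroxybut-3-en-1-yl]-3-[(2-methoxy-2-oxoacetyl)oxy]cyclopropane-1-carboxylate
Product: 10 (2R,3S)-5-oxo-2-(prop-2-en-1-yl)oxolane-3-carbaldehyde, via cyclopropanol 8 (not isolated), via hydroxy aldehyde 9 (not isolated)
Conditions: Ba(OH)2·8H2O, MeOH, 0 °C
Reagents that add atoms: none
Why: Hydroxide removes the activated oxalate, the donor–acceptor cyclopropanolate opens by retro-aldol cleavage of the bond to the ester-bearing carbon, and the C6 hydroxyl lactonises on the liberated CH2CO2Et arm, so that C4 keeps its configuration and the trans lactone is also the thermodynamic epimer at the formyl-bearing carbon.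

Step 5
Reactants: 10 (2R,3S)-5-oxo-2-(prop-2-en-1-yl)oxolane-3-carbaldehyde
Product: 11 (4R,5R)-4-(hydroxymethyl)-5-(prop-2-en-1-yl)oxolan-2-one
Conditions: NaBH4, MeOH, −20 → 0 °C; aq. NH4Cl
Reagents that add atoms: none
Why: Chemoselective borohydride reduction, since an aldehyde is reduced far faster than a γ-lactone at low temperature, and the buffered quench keeps the alkoxide from starting acyl migration.

Step 6
Reactants: 11 (4R,5R)-4-(hydroxymethyl)-5-(prop-2-en-1-yl)oxolan-2-one
Product: 12 (4R,5R)-4-{[(tert-butyldimethylsilyl)oxy]methyl}-5-(prop-2-en-1-yl)oxolan-2-one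
Conditions: TBSCl, imidazole, CH2Cl2, 0 °C → rt
Reagents that add atoms: tert-butyldimethylsilyl chloride CC(C)(C)[Si](C)(C)Cl
Why: Standard silylation of a primary alcohol, needed so that the hydroxyl neither forms a lactol with the aldehyde of step 7 nor quenches the phosphonate anion of step 12.

Step 7
Reactants: 12 (4R,5R)-4-{[(tert-butyldimethylsilyl)oxy]methyl}-5-(prop-2-en-1-yl)oxolan-2-one
Product: 14 2-[(2R,3R)-3-{[(tert-butyldimethylsilyl)oxy]methyl}-5-oxooxolan-2-yl]acetaldehyde, via secondary ozonide 13 (not isolated)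
Conditions: O3, CH2Cl2, −78 °C; then Me2S, −78 °C → rt; used without chromatography
Reagents that add atoms: ozone [O-][O+]=O
Why: Ozonolysis of the monosubstituted alkene with reductive work-up, to which lactone and silyl ether are inert, and the β-acyloxy aldehyde is carried on at once to avoid elimination.

Step 8
Reactants: 15 dihydro-β-ionone
Product: 17 2-(but-3-yn-1-yl)-1,3,3-trimethylcyclohex-1-ene, via enol phosphate 16 (not isolated)
Conditions: LDA, THF, −78 °C; ClP(O)(OEt)2, −78 °C → rt; then LDA (2.3 equiv), THF, −78 °C → rt; H2O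
Reagents that add atoms: none
Why: Methyl ketone to terminal alkyne conversion by the enol phosphate elimination method, that is, kinetic deprotonation at the methyl group, O-phosphorylation and base-induced β-elimination of diethyl phosphate.

Step 9
Reactants: 17 2-(but-3-yn-1-yl)-1,3,3-trimethylcyclohex-1-ene
Product: 20 (3E)-4-methyl-6-(2,6,6-trimethylcyclohex-1-en-1-yl)hex-3-en-1-ol, via alkenylalane 18 (not isolated), via lithium alanate 19 (not isolated)
Conditions: Me3Al, Cp2ZrCl2 (cat.), CH2Cl2, rt; excess Me3Al evaporated; n-BuLi, hexane/THF, 0 °C; oxirane, −78 °C → rt; cold 3 M HCl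
Reagents that add atoms: trimethylaluminium C[Al](C)C; oxirane C1CO1
Why: Negishi zirconium-catalysed carboalumination adds methyl and aluminium syn with aluminium at the terminus, which fixes the E trisubstituted alkene, and the more nucleophilic alanate opens oxirane with retention of the alkene geometry.

Step 10
Reactants: 20 (3E)-4-methyl-6-(2,6,6-trimethylcyclohex-1-en-1-yl)hex-3-en-1-ol
Product: 21 2-[(3E)-6-iodo-3-methylhex-3-en-1-yl]-1,3,3-trimethylcyclohex-1-ene
Conditions: I2, PPh3, imidazole, CH2Cl2, 0 °C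
Reagents that add atoms: iodine II
Why: Appel-type (Garegg–Samuelsson) iodination replaces the primary hydroxyl by SN2 displacement of the oxyphosphonium group under near-neutral conditions that leave both alkenes alone.

Step 11
Reactants: 21 2-[(3E)-6-iodo-3-methylhex-3-en-1-yl]-1,3,3-trimethylcyclohex-1-ene; 22 methyl bis(2,2,2-trifluoroethyl)phosphonoacetate
Product: 23 methyl (5E)-2-[bis(2,2,2-trifluoroethoxy)phosphoryl]-6-methyl-8-(2,6,6-trimethylcyclohex-1-en-1-yl)oct-5-enoate (racemic at C2)
Conditions: NaH, DMF, 0 °C → rt, 22 in slight excess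
Reagents that add atoms: none
Why: SN2 alkylation of the stabilised sodium phosphonoacetate anion with a primary iodide, where excess 22 limits dialkylation, the weakly basic anion disfavours E2, and the racemic α-centre is destroyed in step 12.

Step 12
Reactants: 14 2-[(2R,3R)-3-{[(tert-butyldimethylsilyl)oxy]methyl}-5-oxooxolan-2-yl]acetaldehyde; 23 methyl (5E)-2-[bis(2,2,2-trifluoroethoxy)phosphoryl]-6-methyl-8-(2,6,6-trimethylcyclohex-1-en-1-yl)oct-5-enoate
Product: 24 methyl (2Z,5E)-2-{2-[(2R,3R)-3-{[(tert-butyldimethylsilyl)oxy]methyl}-5-oxooxolan-2-yl]ethylidene}-6-methyl-8-(2,6,6-trimethylcyclohex-1-en-1-yl)oct-5-enoate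
Conditions: 23, KHMDS (slightly less than 23), 18-crown-6, THF, −78 °C; then 14, −78 °C
Reagents that add atoms: none
Why: Still–Gennari variant of the Horner–Wadsworth–Emmons olefination, in which the electron-poor phosphonate and the dissociated potassium ion make collapse of the kinetic adduct faster than its equilibration, placing the ester cis to the CH2 that leads to C6 (Z), while the preformed anion at −78 °C spares the lactone and its β-acyloxy linkage.

Step 13
Reactants: 24 methyl (2Z,5E)-2-{2-[(2R,3R)-3-{[(tert-butyldimethylsilyl)oxy]methyl}-5-oxooxolan-2-yl]ethylidene}-6-methyl-8-(2,6,6-trimethylcyclohex-1-en-1-yl)oct-5-enoate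
Product: 27 (6R)-3-[(3E)-4-methyl-6-(2,6,6-trimethylcyclohex-1-en-1-yl)hex-3-en-1-yl]-6-[(3R)-5-oxooxolan-3-yl]-5,6-dihydro-2H-pyran-2-one, via primary alcohol 25 (not isolated), via secondary alcohol 26 (not isolated)
Conditions: CSA (cat.), MeOH, rt; then solvent change to toluene, 4 Å MS, 60 °C
Reagents that add atoms: none
Why: Acid-catalysed desilylation followed by translactonisation (transesterification), in which the freed C5 hydroxyl takes over the C2 acyl group from the C6 oxygen either directly or through the methanol-opened ester, the released C6 hydroxyl closes on the cis-disposed enoate ester (the classical lactonisation of δ-hydroxy Z-enoates), and removal of methanol makes the bis-lactone the sink, with no C–O bond at a stereocentre broken, so both centres are retained.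

Compound list
1 | methyl furan-2-carboxylate | COC(=O)c1ccco1 | starting material
2 | ethyl diazoacetate | CCOC(=O)C=[N+]=[N-] | starting material
3 | 6-ethyl 3-methyl (1R,5R,6R)-2-oxabicyclo[3.1.0]hex-3-ene-3,6-dicarboxylate (exo ester) | COC(=O)C1=C[C@@H]2[C@@H](C(=O)OCC)[C@@H]2O1 | intermediate
4 | bridged secondary ozonide of 3 (new bridgehead centres undefined) | COC(=O)C12OOC(O1)[C@@H]3[C@@H](C(=O)OCC)[C@@H]3O2 | intermediate
5 | ethyl (1R,2R,3R)-2-formyl-3-[(2-methoxy-2-oxoacetyl)oxy]cyclopropane-1-carboxylate | O=C[C@@H]1[C@@H](C(=O)OCC)[C@@H]1OC(=O)C(=O)OC | intermediate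
6 | allyltrimethylsilane | C=CC[Si](C)(C)C | starting material
7 | ethyl (1R,2S,3R)-2-[(1R)-1-hydroxybut-3-en-1-yl]-3-[(2-methoxy-2-oxoacetyl)oxy]cyclopropane-1-carboxylate | C=CC[C@@H](O)[C@@H]1[C@@H](C(=O)OCC)[C@@H]1OC(=O)C(=O)OC | intermediate
8 | cyclopropanol from oxalate cleavage of 7 | C=CC[C@@H](O)[C@@H]1[C@@H](C(=O)OCC)[C@@H]1O | intermediate
9 | ethyl (3S,4R)-3-formyl-4-hydroxyhept-6-enoate | C=CC[C@@H](O)[C@@H](C=O)CC(=O)OCC | intermediate
10 | (2R,3S)-5-oxo-2-(prop-2-en-1-yl)oxolane-3-carbaldehyde (trans) | C=CC[C@@H]1[C@@H](C=O)CC(=O)O1 | intermediate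
11 | (4R,5R)-4-(hydroxymethyl)-5-(prop-2-en-1-yl)oxolan-2-one | C=CC[C@@H]1[C@@H](CO)CC(=O)O1 | intermediate
12 | (4R,5R)-4-{[(tert-butyldimethylsilyl)oxy]methyl}-5-(prop-2-en-1-yl)oxolan-2-one | C=CC[C@@H]1[C@@H](CO[Si](C)(C)C(C)(C)C)CC(=O)O1 | intermediate
13 | 1,2,4-trioxolane (secondary ozonide) of 12 (trioxolane centre undefined) | C1OOC(O1)C[C@@H]2[C@@H](CO[Si](C)(C)C(C)(C)C)CC(=O)O2 | intermediate
14 | 2-[(2R,3R)-3-{[(tert-butyldimethylsilyl)oxy]methyl}-5-oxooxolan-2-yl]acetaldehyde | O=CC[C@@H]1[C@@H](CO[Si](C)(C)C(C)(C)C)CC(=O)O1 | intermediate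
15 | dihydro-β-ionone | CC1=C(CCC(C)=O)C(C)(C)CCC1 | starting material
16 | diethyl 4-(2,6,6-trimethylcyclohex-1-en-1-yl)but-1-en-2-yl phosphate | C=C(CCC1=C(C)CCCC1(C)C)OP(=O)(OCC)OCC | intermediate
17 | 2-(but-3-yn-1-yl)-1,3,3-trimethylcyclohex-1-ene | C#CCCC1=C(C)CCCC1(C)C | intermediate
18 | (E)-dimethyl[2-methyl-4-(2,6,6-trimethylcyclohex-1-en-1-yl)but-1-en-1-yl]alane | C[Al](C)/C=C(\C)CCC1=C(C)CCCC1(C)C | intermediate
19 | lithium n-butyl(dimethyl)[(E)-2-methyl-4-(2,6,6-trimethylcyclohex-1-en-1-yl)but-1-en-1-yl]alanate | [Li+].CCCC[Al-](C)(C)/C=C(\C)CCC1=C(C)CCCC1(C)C | intermediate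
20 | (3E)-4-methyl-6-(2,6,6-trimethylcyclohex-1-en-1-yl)hex-3-en-1-ol | OCC/C=C(\C)CCC1=C(C)CCCC1(C)C | intermediate
21 | 2-[(3E)-6-iodo-3-methylhex-3-en-1-yl]-1,3,3-trimethylcyclohex-1-ene | ICC/C=C(\C)CCC1=C(C)CCCC1(C)C | intermediate
22 | methyl bis(2,2,2-trifluoroethyl)phosphonoacetate | COC(=O)CP(=O)(OCC(F)(F)F)OCC(F)(F)F | starting material
23 | methyl (5E)-2-[bis(2,2,2-trifluoroethoxy)phosphoryl]-6-methyl-8-(2,6,6-trimethylcyclohex-1-en-1-yl)oct-5-enoate (racemic at C2) | COC(=O)C(CC/C=C(\C)CCC1=C(C)CCCC1(C)C)P(=O)(OCC(F)(F)F)OCC(F)(F)F | intermediate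
24 | methyl (2Z,5E)-2-{2-[(2R,3R)-3-{[(tert-butyldimethylsilyl)oxy]methyl}-5-oxooxolan-2-yl]ethylidene}-6-methyl-8-(2,6,6-trimethylcyclohex-1-en-1-yl)oct-5-enoate | COC(=O)/C(CC/C=C(\C)CCC1=C(C)CCCC1(C)C)=C\C[C@@H]2[C@@H](CO[Si](C)(C)C(C)(C)C)CC(=O)O2 | intermediate
25 | desilylated 24, with free CH2OH on the trans lactone | COC(=O)/C(CC/C=C(\C)CCC1=C(C)CCCC1(C)C)=C\C[C@@H]2[C@@H](CO)CC(=O)O2 | intermediate
26 | methyl (2Z,5E)-2-{(3R)-3-hydroxy-3-[(3R)-5-oxooxolan-3-yl]propylidene}-6-methyl-8-(2,6,6-trimethylcyclohex-1-en-1-yl)oct-5-enoate | COC(=O)/C(CC/C=C(\C)CCC1=C(C)CCCC1(C)C)=C\C[C@@H](O)[C@H]2COC(=O)C2 | intermediate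
27 | (6R)-3-[(3E)-4-methyl-6-(2,6,6-trimethylcyclohex-1-en-1-yl)hex-3-en-1-yl]-6-[(3R)-5-oxooxolan-3-yl]-5,6-dihydro-2H-pyran-2-one | CC1=C(CC/C(C)=C/CCC2=CC[C@H]([C@H]3COC(=O)C3)OC2=O)C(C)(C)CCC1 | target

Total step count: 13. Longest linear sequence: 9 (steps 1–7, 12, 13). The tail branch (steps 8–11) joins at step 12.

Steps most likely to fail

1. Step 13.
- What may go wrong: the acyl migration between the two γ-lactones may stall at an unfavourable equilibrium. The liberated primary hydroxyl may add to the enoate in a 6-exo oxa-Michael process. Prolonged acid may begin to protonate the tail diene.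
- Fallback (sets out from 7, rejoins at 26): the migration is made unnecessary by never letting the C6 oxygen lactonise. Carbinol 7 is silylated (TBSOTf, 2,6-lutidine, CH2Cl2, −78 °C) to the silyl ether F1. Treatment with NaBH4 in MeOH containing Et3N at −20 °C cleaves the oxalate and unzips the cyclopropane to the silyloxy aldehyde F2. F2 is reduced before it can epimerise to the hydroxy ester F3, which closes through the primary oxygen to the 4-substituted butyrolactone F4. Ozonolysis through the ozonide F5 gives the β-silyloxy aldehyde F6, and Still–Gennari olefination with 23 gives the Z-enoate F7. CSA in MeOH then removes the silyl group to give 26, which lactonises to 27 as in step 13.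

2. Step 12.
- What may go wrong: β-elimination of the lactone carboxylate from the β-acyloxy aldehyde under the basic olefination conditions, and erosion of Z-selectivity with the α-branched phosphonate.
- Fallback (sets out from 12 and 23, rejoins at 27): ring-closing metathesis needs no aldehyde and enforces the cis geometry through the ring. Lactone 12 is opened with Me(MeO)NH·HCl/AlMe3 (CH2Cl2, 0 °C) to the hydroxy Weinreb amide F8. Phosphonate 23 is converted with aqueous formaldehyde and K2CO3 (Horner–Wadsworth–Emmons methylenation) into the 2-methylene ester F9, which is saponified (LiOH) to the acrylic acid F10. Steglich esterification of F8 with F10 gives the diene ester F11. A second-generation Grubbs catalyst closes the dihydropyranone F12, the tri- and tetrasubstituted tail alkenes staying inert. Aqueous HF in MeCN frees the hydroxy amide F13, which cyclises on the Weinreb amide to give 27.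

3. Step 1.
- What may go wrong: incomplete enantioface discrimination, competing carbene dimerisation, and loss of material in the crystallisation that upgrades the optical purity.
- Fallback (sets out from 1 and 2, rejoins at 3): asymmetric catalysis is replaced by resolution. Rh2(OAc)4-catalysed cyclopropanation (CH2Cl2, slow addition of 2) gives the exo racemate F14. This is separated by preparative chromatography on a chiral stationary phase, and the (1R,5R,6R) enantiomer is carried on as 3.

Further compounds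
F1 | step 13 | ethyl (1R,2R,3R)-2-[(1R)-1-{[tert-butyl(dimethyl)silyl]oxy}but-3-en-1-yl]-3-[(2-methoxy-2-oxoacetyl)oxy]cyclopropane-1-carboxylate | C=CC[C@@H](O[Si](C)(C)C(C)(C)C)[C@@H]1[C@@H](C(=O)OCC)[C@@H]1OC(=O)C(=O)OC
F2 | step 13 | ethyl (3S,4R)-4-{[tert-butyl(dimethyl)silyl]oxy}-3-formylhept-6-enoate | C=CC[C@@H](O[Si](C)(C)C(C)(C)C)[C@@H](C=O)CC(=O)OCC
F3 | step 13 | ethyl (3R,4R)-4-{[tert-butyl(dimethyl)silyl]oxy}-3-(hydroxymethyl)hept-6-enoate | C=CC[C@@H](O[Si](C)(C)C(C)(C)C)[C@@H](CO)CC(=O)OCC
F4 | step 13 | (4R)-4-[(1R)-1-{[tert-butyl(dimethyl)silyl]oxy}but-3-en-1-yl]oxolan-2-one | C=CC[C@@H](O[Si](C)(C)C(C)(C)C)[C@H]1COC(=O)C1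
F5 | step 13 | 1,2,4-trioxolane (secondary ozonide) of F4 | C1OOC(O1)C[C@@H](O[Si](C)(C)C(C)(C)C)[C@H]2COC(=O)C2
F6 | step 13 | (3R)-3-{[tert-butyl(dimethyl)silyl]oxy}-3-[(3R)-5-oxooxolan-3-yl]propanal | O=CC[C@@H](O[Si](C)(C)C(C)(C)C)[C@H]1COC(=O)C1
F7 | step 13 | tert-butyldimethylsilyl ether of 26 | COC(=O)/C(CC/C=C(\C)CCC1=C(C)CCCC1(C)C)=C\C[C@@H](O[Si](C)(C)C(C)(C)C)[C@H]2COC(=O)C2
F8 | step 12 | (3R,4R)-3-({[tert-butyl(dimethyl)silyl]oxy}methyl)-4-hydroxy-N-methoxy-N-methylhept-6-enamide | C=CC[C@@H](O)[C@@H](CO[Si](C)(C)C(C)(C)C)CC(=O)N(C)OC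
F9 | step 12 | methyl (5E)-6-methyl-2-methylidene-8-(2,6,6-trimethylcyclohex-1-en-1-yl)oct-5-enoate | C=C(CC/C=C(\C)CCC1=C(C)CCCC1(C)C)C(=O)OC
F10 | step 12 | (5E)-6-methyl-2-methylidene-8-(2,6,6-trimethylcyclohex-1-en-1-yl)oct-5-enoic acid | C=C(CC/C=C(\C)CCC1=C(C)CCCC1(C)C)C(=O)O
F11 | step 12 | ester of F8 (C4 oxygen) with F10 | C=CC[C@@H](OC(=O)C(=C)CC/C=C(\C)CCC1=C(C)CCCC1(C)C)[C@@H](CO[Si](C)(C)C(C)(C)C)CC(=O)N(C)OC
F12 | step 12 | dihydropyranone carrying the silyloxymethyl Weinreb amide side chain at C6 | CC1=C(CC/C(C)=C/CCC2=CC[C@H]([C@@H](CO[Si](C)(C)C(C)(C)C)CC(=O)N(C)OC)OC2=O)C(C)(C)CCC1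
F13 | step 12 | desilylated F12 (γ-hydroxy Weinreb amide) | CC1=C(CC/C(C)=C/CCC2=CC[C@H]([C@@H](CO)CC(=O)N(C)OC)OC2=O)C(C)(C)CCC1
F14 | step 1 | racemic exo 6-ethyl 3-methyl 2-oxabicyclo[3.1.0]hex-3-ene-3,6-dicarboxylate | COC(=O)C1=C[C@@H]2[C@@H](C(=O)OCC)[C@@H]2O1.COC(=O)C1=C[C@H]2[C@H](C(=O)OCC)[C@H]2O1
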